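**Retrosynthetic overview**
1. Target 5 ⇐ 4: cleave one of two equivalent aryl methyl ethers at the end.
2. 4 ⇐ 3 (key step): enantioselective anti-Markovnikov addition of water across the styrenyl C=C, forming the C2–O bond and setting the (S) centre in one operation.
3. 3 ⇐ 1 + 2: E-selective olefin cross-metathesis of a styrene with a terminal alkene.
4. No ring is formed; the benzene ring is bought intact in 1.

The target's carbinol carbon is (S) (priorities OH > CH2Ar > C13H27 > H).

Assumption: the absolute sense of induction of the new hydration catalyst cannot be known in advance; the route is written with the enantiomer of the anion that gives the (S)-alcohol, and one calibration run settles the choice.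

**Step 1**
Reactants: 1 3,5-dimethoxystyrene; 2 pentadec-1-ene
Product: 3 (E)-1,3-dimethoxy-5-(pentadec-1-en-1-yl)benzene
Conditions: second-generation Hoveyda–Grubbs catalyst RuCl2(1,3-dimesitylimidazolidin-2-ylidene)(=CH-C6H4-2-O-i-Pr) (2 mol%), 2 (3 equiv), CH2Cl2, 40 °C, argon sparge
Reagents that add atoms: none
Why: Olefin cross-metathesis of a styrene with an excess of a terminal alkene gives the thermodynamically preferred (E)-β-alkylstyrene while ethene is purged, and the methyl ethers are inert; no stereocentre is formed.

**Step 2**
Reactants: 3 (E)-1,3-dimethoxy-5-(pentadec-1-en-1-yl)benzene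
Product: 4 (S)-1-(3,5-dimethoxyphenyl)pentadecan-2-ol
Conditions: 9-mesityl-3,6-di-tert-butyl-10-phenylacridinium N-triflyl-3,3'-bis(2,4,6-triisopropylphenyl)-1,1'-binaphthyl-2,2'-diyl phosphoramidate (5 mol%, anion of the handedness required for (S)-4), PhSSPh (10 mol%), H2O (5 equiv), CH2Cl2 (0.05 M), 450 nm LEDs, 0 °C, argon
Reagents that add atoms: water, O
Why: Proposed new method: enantioselective intermolecular anti-Markovnikov hydration of a β-alkylstyrene by chiral-anion-paired photoredox catalysis; the excited acridinium oxidises the conjugated alkene of 3 to its radical cation, which stays ion-paired with the bulky chiral N-triflylphosphoramidate anion; the anion hydrogen-bonds one water molecule and delivers it as a general base to the Si face of C2 (the non-benzylic alkene carbon, where attack leaves the stabilised benzylic radical), forming the C2–O bond and setting the (S) centre; PhSH formed from PhSSPh then gives a hydrogen atom to the benzylic radical and the thiyl radical reoxidises the acridine radical, so the step is an addition with no co-product; the closest known reactions are the racemic acridinium/disulfide anti-Markovnikov hydration of styrenes and the chiral-phosphate-paired acridinium intramolecular hydroetherification of alkenols.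

**Step 3**
Reactants: 4 (S)-1-(3,5-dimethoxyphenyl)pentadecan-2-ol
Product: 5 3-[(2S)-2-hydroxypentadecyl]-5-methoxyphenol
Conditions: NaSEt (4 equiv), DMF, 140 °C, 3 h; then 1 M HCl
Reagents that add atoms: none
Why: SN2 O-demethylation of an aryl methyl ether by ethanethiolate; the two methoxy groups are equivalent so only one mono-phenol can form, the phenoxide produced deactivates the ring toward a second cleavage, and the carbinol centre is not touched.

**Compound list**
1 | 3,5-dimethoxystyrene (1-ethenyl-3,5-dimethoxybenzene) | C=Cc1cc(OC)cc(OC)c1 | starting material
2 | pentadec-1-ene | CCCCCCCCCCCCCC=C | starting material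
3 | (E)-1,3-dimethoxy-5-(pentadec-1-en-1-yl)benzene | CCCCCCCCCCCCC/C=C/c1cc(OC)cc(OC)c1 | intermediate
4 | (S)-1-(3,5-dimethoxyphenyl)pentadecan-2-ol | CCCCCCCCCCCCC[C@H](O)Cc1cc(OC)cc(OC)c1 | intermediate
5 | 3-[(2S)-2-hydroxypentadecyl]-5-methoxyphenol | CCCCCCCCCCCCC[C@H](O)Cc1cc(O)cc(OC)c1 | target

**Totals**
Total step count: 3. Longest linear sequence: 3 steps.

**Steps most likely to fail**

Step 2 (the proposed new hydration) is the main risk. The enantioselectivity may be insufficient, the radical cation may sit largely on the dimethoxyarene and react sluggishly at the alkene, and product 4 may be re-oxidised or add to a second radical cation to give an ether. The configuration and ee of 4 are checked by chiral HPLC and Mosher ester analysis against material from the fallback. The fallback uses known chemistry, sets out from 3 and comes back at 4. Asymmetric epoxidation of 3 with the L-fructose-derived ketone 1,2:4,5-di-O-isopropylidene-β-L-erythro-2,3-hexodiulo-2,6-pyranose (30 mol%), Oxone and K2CO3 in MeCN/dimethoxymethane/aqueous buffer at 0 °C gives (2S,3S)-2-(3,5-dimethoxyphenyl)-3-tridecyloxirane F1. Hydrogenolysis of F1 with 10% Pd/C and H2 (1 atm) in EtOAc at room temperature cleaves only the benzylic C–O bond and leaves the (S) carbinol centre untouched, giving 4.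

Step 1 may give a lower yield than hoped because the styrene and the alkene both homodimerise, and the E/Z ratio may fall short. The fallback sets out from 1 and comes back at 3. It is a photoinduced palladium-catalysed alkyl Heck reaction of 1 with 1-bromotridecane (PdCl2(PPh3)2, Xantphos, K2CO3, DMA, blue LEDs, room temperature), which joins the chain to the vinyl terminus by a radical path and gives the E-alkene 3 directly; no new compound is made on the way (F0).

Step 3 may over-run to the resorcinol or stall. The fallback sets out from 4 and comes back at 5. Exhaustive demethylation of 4 with BBr3 in CH2Cl2 from −78 to 0 °C (kept cold so the secondary alcohol survives as its borate) gives 5-[(2S)-2-hydroxypentadecyl]benzene-1,3-diol F2. Mono-O-methylation of one of its two equivalent phenols with dimethyl sulfate (1.0 equiv) and K2CO3 in acetone then gives 5; recovered F2 is recycled and any dimethyl ether re-enters as 4.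

**Further compounds**
F0 | step 1 | none | none
F1 | step 2 | (2S,3S)-2-(3,5-dimethoxyphenyl)-3-tridecyloxirane | CCCCCCCCCCCCC[C@@H]1O[C@H]1c1cc(OC)cc(OC)c1
F2 | step 3 | 5-[(2S)-2-hydroxypentadecyl]benzene-1,3-diol | CCCCCCCCCCCCC[C@H](O)Cc1cc(O)cc(O)c1
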